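**Retrosynthetic overview**

- Feature: with the side chain numbered C1' (ArO–CH2) to C8' (=CH2), the E alkene C2'=C3' carries its C3' methyl cis to C1'. That is the pattern left by syn addition of CH3 and a metal across a terminal C2'≡C3' alkyne, so the C3'–CH3 and C1'–C2' bonds are cut together.
- Target ⇒ C5'/C6' acetonide ⇒ (key step) homopropargylic dioxolane alkyne + trimethylaluminium + 7-(chloromethoxy)-8-methoxycoumarin, in which C1' sits on the coumarin O7 as a carbon electrophile.
- Alkyne ⇒ 2-deoxy-D-ribose: its erythro C3/C4 diol is C5'(S)/C6'(R) unchanged, C1 becomes C3' by Ohira–Bestmann alkynylation, and C5 becomes the C7' isopropenyl carbon by oxidation, MeMgBr addition, oxidation and methylenation.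
- Chloromethyl ether ⇒ 7-hydroxy-8-methoxycoumarin + chloromethyl methyl sulfide, via the methylthiomethyl ether.
- Rings: the coumarin bicycle is bought intact and no ring of the target is built. The only ring made is the temporary dioxolane (step 1), opened in the last step.

Key step: step 9

Remark: 2-deoxy-D-ribose is drawn open-chain although it reacts as its pyranose, 7-hydroxy-8-methoxycoumarin is taken as purchasable, and the side-chain atoms keep the labels C1' to C8' in every intermediate.

**Route**

Step 1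
Reactants: 1 2-deoxy-D-ribose
Product: 2 2-deoxy-3,4-O-isopropylidene-D-erythro-pentopyranose [(3aR,7aS)-2,2-dimethyltetrahydro-4H-[1,3]dioxolo[4,5-c]pyran-6-ol, anomeric mixture]
Conditions: 2-methoxypropene, pyridinium p-toluenesulfonate (cat.), EtOAc, −10 °C to rt
Reagents that add atoms: 2-methoxypropene, C=C(C)OC
Why: Kinetic acid-catalysed acetonation with an enol ether should trap the cis-3,4-diol of the pyranose as a cis-fused dioxolane and leave the lactol OH free; C3 and C4 are not touched.

Step 2
Reactants: 2 2-deoxy-3,4-O-isopropylidene-D-erythro-pentopyranose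
Product: 4 [(4R,5S)-2,2-dimethyl-5-(prop-2-yn-1-yl)-1,3-dioxolan-4-yl]methanol, via open-chain hydroxy aldehyde 3 (not isolated)
Conditions: dimethyl (1-diazo-2-oxopropyl)phosphonate, K2CO3, MeOH, rt to 50 °C
Reagents that add atoms: dimethyl (1-diazo-2-oxopropyl)phosphonate, CC(=O)C(=[N+]=[N-])P(=O)(OC)OC
Why: Ohira–Bestmann alkynylation: the lactol opens to aldehyde 3 in basic methanol and the diazomethylphosphonate anion generated in the flask turns CHO into C≡CH with one added carbon; the carbon next to the aldehyde is a CH2 group, so nothing can epimerise.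

Step 3
Reactants: 4 [(4R,5S)-2,2-dimethyl-5-(prop-2-yn-1-yl)-1,3-dioxolan-4-yl]methanol
Product: 5 (4S,5S)-2,2-dimethyl-5-(prop-2-yn-1-yl)-1,3-dioxolane-4-carbaldehyde
Conditions: Dess–Martin periodinane, CH2Cl2, 0 °C to rt; crude aldehyde used at once
Reagents that add atoms: none
Why: Dess–Martin oxidation is base-free, so the oxygen-bearing centre next to the new aldehyde (the future C6') on the cis-dioxolane should not epimerise.

Step 4
Reactants: 5 (4S,5S)-2,2-dimethyl-5-(prop-2-yn-1-yl)-1,3-dioxolane-4-carbaldehyde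
Product: 6 1-[(4R,5S)-2,2-dimethyl-5-(prop-2-yn-1-yl)-1,3-dioxolan-4-yl]ethan-1-ol (both carbinol epimers)
Conditions: MeMgBr, THF, −78 °C; aq. NH4Cl
Reagents that add atoms: methylmagnesium bromide, C[Mg]Br
Why: Grignard 1,2-addition to the aldehyde at −78 °C outruns deprotonation of the alkyne C–H; the new carbinol centre forms as a mixture and is erased by the next oxidation.

Step 5
Reactants: 6 1-[(4R,5S)-2,2-dimethyl-5-(prop-2-yn-1-yl)-1,3-dioxolan-4-yl]ethan-1-ol
Product: 7 1-[(4S,5S)-2,2-dimethyl-5-(prop-2-yn-1-yl)-1,3-dioxolan-4-yl]ethan-1-one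
Conditions: Dess–Martin periodinane, CH2Cl2, 0 °C to rt
Reagents that add atoms: none
Why: Dess–Martin oxidation of the secondary alcohol should give the methyl ketone without base, so the adjacent ring stereocentre keeps its cis relationship.

Step 6
Reactants: 7 1-[(4S,5S)-2,2-dimethyl-5-(prop-2-yn-1-yl)-1,3-dioxolan-4-yl]ethan-1-one
Product: 8 (4S,5R)-2,2-dimethyl-4-(prop-2-yn-1-yl)-5-(prop-1-en-2-yl)-1,3-dioxolane
Conditions: Zn, CH2Br2, TiCl4, THF, −40 to 5 °C (reagent aged); then 7, CH2Cl2, 0 °C to rt; cold concentration (volatile product)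
Reagents that add atoms: dibromomethane, BrCBr
Why: Takai–Lombardo methylenation uses a non-basic zinc–titanium methylene reagent that converts enolisable α-alkoxy ketones into 1,1-disubstituted alkenes without epimerisation, which a basic phosphorus ylide would risk.

Step 7
Reactants: 9 7-hydroxy-8-methoxy-2H-chromen-2-one; 10 chloromethyl methyl sulfide
Product: 11 8-methoxy-7-[(methylsulfanyl)methoxy]-2H-chromen-2-one
Conditions: NaH, NaI (cat.), DMF, 0 °C to rt
Reagents that add atoms: none
Why: Williamson-type O-alkylation of the sodium phenoxide by the sulfur-activated chloride (through the iodide) should give the methylthiomethyl ether, and the lactone is inert to the phenoxide.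

Step 8
Reactants: 11 8-methoxy-7-[(methylsulfanyl)methoxy]-2H-chromen-2-one
Product: 12 7-(chloromethoxy)-8-methoxy-2H-chromen-2-one
Conditions: SO2Cl2, CH2Cl2, 0 °C; volatiles removed in vacuo; crude 12 used at once under argon
Reagents that add atoms: sulfuryl chloride, O=S(=O)(Cl)Cl
Why: Chlorinolysis of the O,S-acetal: sulfur is chlorinated to a chlorosulfonium ion that fragments to the aryloxymethyl cation and chloride with loss of MeSCl, the established conversion of aryl methylthiomethyl ethers into aryl chloromethyl ethers.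

Step 9
Reactants: 8 (4S,5R)-2,2-dimethyl-4-(prop-2-yn-1-yl)-5-(prop-1-en-2-yl)-1,3-dioxolane; 13 trimethylaluminium; 12 7-(chloromethoxy)-8-methoxy-2H-chromen-2-one
Product: 15 7-({(2E)-4-[(4S,5R)-2,2-dimethyl-5-(prop-1-en-2-yl)-1,3-dioxolan-4-yl]-3-methylbut-2-en-1-yl}oxy)-8-methoxy-2H-chromen-2-one, via alkenyldimethylalane 14 (not isolated)
Conditions: Me3Al (2.5 equiv), Cp2ZrCl2 (0.25 equiv), CH2Cl2, 0 °C to rt; volatiles (excess Me3Al) removed in vacuo; CH2Cl2, 12 (1.5 equiv), −20 to 0 °C; aq. potassium sodium tartrate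
Reagents that add atoms: none
Why: Cp2ZrCl2 and Me3Al form a bimetallic methylzirconium species that adds CH3 and metal syn across the terminal alkyne, methyl to the internal carbon C3' and metal to the terminal carbon C2', and exchange to aluminium gives the (E)-alkenyldimethylalane 14 (Negishi zirconium-catalysed carboalumination). With excess Me3Al pumped off, the Lewis-acidic aluminium ionises α-chloro ether 12 to an aryloxymethyl oxocarbenium–chloroaluminate pair and the alkenyl group, which transfers in preference to methyl, bonds to C1' with retention at C2'; the closest known reaction is the alkylation of carboalumination-derived alkenylalanes by chloromethyl methyl ether. No ring is closed and no stereocentre is formed, C5' and C6' being spectators held in the dioxolane. The step needs regioselectivity (aluminium on the less hindered terminal carbon, as is normal for homopropargylic ethers), E geometry (fixed by syn addition and retentive C–Al to C–C exchange, provided the mixture is not heated) and chemoselectivity. The 1,1-disubstituted C7'=C8' alkene does not carbometalate under these conditions, and the ionised chloromethyl ether is far more electrophilic than the lactone carbonyl or the coumarin C3=C4 bond, which alkenylalanes are not expected to attack at or below 0 °C. Low temperature and short contact should keep Me3Al and the Me2AlCl formed from opening the acetonide.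

Step 10
Reactants: 15 7-({(2E)-4-[(4S,5R)-2,2-dimethyl-5-(prop-1-en-2-yl)-1,3-dioxolan-4-yl]-3-methylbut-2-en-1-yl}oxy)-8-methoxy-2H-chromen-2-one
Product: 16 7-{[(2E,5S,6R)-5,6-dihydroxy-3,7-dimethylocta-2,7-dien-1-yl]oxy}-8-methoxy-2H-chromen-2-one (CNP0214345.2)
Conditions: AcOH/H2O 4:1, 40 °C
Reagents that add atoms: none
Why: Acid-catalysed acetal hydrolysis releases acetone and the diol without breaking a C–O bond at C5' or C6', and acetic acid is too weak to ionise the allylic aryl ether at C1' or the allylic alcohol at C6'.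

**Compound list**

1 | 2-deoxy-D-ribose (drawn open-chain) | O=CC[C@H](O)[C@H](O)CO | starting material
2 | 2-deoxy-3,4-O-isopropylidene-D-erythro-pentopyranose, anomeric mixture | OC1C[C@@H]2OC(C)(C)O[C@@H]2CO1 | intermediate
3 | 2-[(4S,5R)-5-(hydroxymethyl)-2,2-dimethyl-1,3-dioxolan-4-yl]acetaldehyde | OC[C@H]1OC(C)(C)O[C@H]1CC=O | intermediate (not isolated)
4 | [(4R,5S)-2,2-dimethyl-5-(prop-2-yn-1-yl)-1,3-dioxolan-4-yl]methanol | OC[C@H]1OC(C)(C)O[C@H]1CC#C | intermediate
5 | (4S,5S)-2,2-dimethyl-5-(prop-2-yn-1-yl)-1,3-dioxolane-4-carbaldehyde | O=C[C@H]1OC(C)(C)O[C@H]1CC#C | intermediate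
6 | 1-[(4R,5S)-2,2-dimethyl-5-(prop-2-yn-1-yl)-1,3-dioxolan-4-yl]ethan-1-ol, both carbinol epimers | CC(O)[C@H]1OC(C)(C)O[C@H]1CC#C | intermediate
7 | 1-[(4S,5S)-2,2-dimethyl-5-(prop-2-yn-1-yl)-1,3-dioxolan-4-yl]ethan-1-one | CC(=O)[C@H]1OC(C)(C)O[C@H]1CC#C | intermediate
8 | (4S,5R)-2,2-dimethyl-4-(prop-2-yn-1-yl)-5-(prop-1-en-2-yl)-1,3-dioxolane | C=C(C)[C@H]1OC(C)(C)O[C@H]1CC#C | intermediate
9 | 7-hydroxy-8-methoxy-2H-chromen-2-one | Oc1ccc2ccc(=O)oc2c1OC | starting material
10 | chloromethyl methyl sulfide | CSCCl | starting material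
11 | 8-methoxy-7-[(methylsulfanyl)methoxy]-2H-chromen-2-one | CSCOc1ccc2ccc(=O)oc2c1OC | intermediate
12 | 7-(chloromethoxy)-8-methoxy-2H-chromen-2-one | ClCOc1ccc2ccc(=O)oc2c1OC | intermediate
13 | trimethylaluminium | C[Al](C)C | starting material
14 | {(1E)-3-[(4S,5R)-2,2-dimethyl-5-(prop-1-en-2-yl)-1,3-dioxolan-4-yl]-2-methylprop-1-en-1-yl}dimethylalumane | C=C(C)[C@H]1OC(C)(C)O[C@H]1C/C(C)=C/[Al](C)C | intermediate (not isolated)
15 | 7-({(2E)-4-[(4S,5R)-2,2-dimethyl-5-(prop-1-en-2-yl)-1,3-dioxolan-4-yl]-3-methylbut-2-en-1-yl}oxy)-8-methoxy-2H-chromen-2-one | C=C(C)[C@H]1OC(C)(C)O[C@H]1C/C(C)=C/COc1ccc2ccc(=O)oc2c1OC | intermediate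
16 | 7-{[(2E,5S,6R)-5,6-dihydroxy-3,7-dimethylocta-2,7-dien-1-yl]oxy}-8-methoxy-2H-chromen-2-one | C=C(C)[C@@H](O)[C@@H](O)C/C(C)=C/COc1ccc2ccc(=O)oc2c1OC | target

**Step count and risks**

Total step count: 10. Longest linear sequence: 8 steps (steps 1 to 6, 9 and 10); the coumarin arm (steps 7 and 8) joins at step 9.

Steps most likely to fail:

1. Step 9. The dioxolane may be opened by the aluminium Lewis acids during carbometalation. Methyl may transfer in place of alkenyl. The oxocarbenium ion may be captured by the C7'=C8' alkene. The aryloxymethyl chloride may ionise too sluggishly or be consumed at the lactone. The fallback sets out from alkyne 8. Carboalumination as in step 9 gives alane 14, and n-BuLi (hexane/THF, −78 °C) converts it into lithium butyl{(1E)-3-[(4S,5R)-2,2-dimethyl-5-(prop-1-en-2-yl)-1,3-dioxolan-4-yl]-2-methylprop-1-en-1-yl}dimethylaluminate F1. Paraformaldehyde (THF, −78 °C to rt) should then give (2E)-4-[(4S,5R)-2,2-dimethyl-5-(prop-1-en-2-yl)-1,3-dioxolan-4-yl]-3-methylbut-2-en-1-ol F2. Mitsunobu etherification of F2 with phenol 9 (PPh3, DIAD, THF, 0 °C) rejoins the route at compound 15. This path also bypasses chloromethyl ether 12 if steps 7 and 8 do not deliver it cleanly.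

2. Step 6. The zinc–titanium methylene reagent may engage the terminal alkyne, or slow methylenation may leave the ketone long enough to epimerise at the ring carbon next to the carbonyl. The fallback sets out from ketone 7. Me3SiCH2Li premixed with anhydrous CeCl3 (THF, −78 °C, one extra equivalent for the alkyne C–H) should add to the carbonyl without enolisation and give 2-[(4S,5S)-2,2-dimethyl-5-(prop-2-yn-1-yl)-1,3-dioxolan-4-yl]-1-(trimethylsilyl)propan-2-ol F3. KN(SiMe3)2 (THF, 0 °C) should then trigger Peterson syn-elimination, coming back to the route at alkyne 8.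

3. Step 10. A cis-4,5-disubstituted dioxolane may need acid strong enough to ionise the allylic C1'–O bond (loss of the coumarin phenol, allylic transposition) or the C6' allylic alcohol. The fallback sets out from alkyne 8, where no aryl allyl ether is present yet. 1 M HCl in MeOH (rt) should free (3R,4S)-2-methylhept-1-en-6-yne-3,4-diol F4. TESCl, imidazole, DMF should give (3R,4S)-2-methyl-3,4-bis[(triethylsilyl)oxy]hept-1-en-6-yne F5. The conditions of step 9 with 13 and 12 should take F5 through {(1E,4S,5R)-2,6-dimethyl-4,5-bis[(triethylsilyl)oxy]hepta-1,6-dien-1-yl}dimethylalumane F6 to 7-({(2E,5S,6R)-3,7-dimethyl-5,6-bis[(triethylsilyl)oxy]octa-2,7-dien-1-yl}oxy)-8-methoxy-2H-chromen-2-one F7. HF·pyridine in THF/pyridine at 0 °C then removes both silyl groups and the route is rejoined at target 16. Silyl ethers also resist Me3Al, so this swap answers acetonide loss in step 9 as well.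

**Further compounds**

F1 | step 9 | lithium butyl{(1E)-3-[(4S,5R)-2,2-dimethyl-5-(prop-1-en-2-yl)-1,3-dioxolan-4-yl]-2-methylprop-1-en-1-yl}dimethylaluminate | C=C(C)[C@H]1OC(C)(C)O[C@H]1C/C(C)=C/[Al-](C)(C)CCCC.[Li+]
F2 | step 9 | (2E)-4-[(4S,5R)-2,2-dimethyl-5-(prop-1-en-2-yl)-1,3-dioxolan-4-yl]-3-methylbut-2-en-1-ol | C=C(C)[C@H]1OC(C)(C)O[C@H]1C/C(C)=C/CO
F3 | step 6 | 2-[(4S,5S)-2,2-dimethyl-5-(prop-2-yn-1-yl)-1,3-dioxolan-4-yl]-1-(trimethylsilyl)propan-2-ol, either carbinol configuration | C[Si](C)(C)CC(C)(O)[C@H]1OC(C)(C)O[C@H]1CC#C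
F4 | step 10 | (3R,4S)-2-methylhept-1-en-6-yne-3,4-diol | C=C(C)[C@@H](O)[C@@H](O)CC#C
F5 | step 10 | (3R,4S)-2-methyl-3,4-bis[(triethylsilyl)oxy]hept-1-en-6-yne | C=C(C)[C@@H](O[Si](CC)(CC)CC)[C@@H](O[Si](CC)(CC)CC)CC#C
F6 | step 10 | {(1E,4S,5R)-2,6-dimethyl-4,5-bis[(triethylsilyl)oxy]hepta-1,6-dien-1-yl}dimethylalumane | C=C(C)[C@@H](O[Si](CC)(CC)CC)[C@@H](O[Si](CC)(CC)CC)C/C(C)=C/[Al](C)C
F7 | step 10 | 7-({(2E,5S,6R)-3,7-dimethyl-5,6-bis[(triethylsilyl)oxy]octa-2,7-dien-1-yl}oxy)-8-methoxy-2H-chromen-2-one | C=C(C)[C@@H](O[Si](CC)(CC)CC)[C@@H](O[Si](CC)(CC)CC)C/C(C)=C/COc1ccc2ccc(=O)oc2c1OC
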